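## Plan

- Retrosynthetic cuts: first the biaryl C7–C7′ bond (Suzuki). In the dihydronaphthalene half, the C1–OH bond is cut and C1 is re-closed onto C3, which gives an acetylcyclopropane fused to an indan-1-ol. The naphthol half is the same monomer after ring enlargement and oxidation.
- Enabling feature: in the 1,2-dihydronaphthalen-1-ol ring, carbinol C1 (benzylic, on the aryl carbon ortho to the phenol oxygen) is homoallylic to the C3=C4 styrene bond and C2 carries the acetyl group. C1–C2–C3 can therefore exist as a cyclopropane whose fusion bond C1–C3 is cut when a cation appears at C4; the acetyl group on the apex blocks the other cleavage.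
- Forward, common part: 4-hydroxyindan-1-one → bromide, silyl ether, 2-methylindenone → CBS reduction → carbenoid cyclopropanation → bicyclic carbinol 12, which serves both halves.
- Forward, end game: 12 → ring enlargement and oxidation → bromonaphthol 16; 12 → boronate 17; Suzuki → 18; ring enlargement five → six on the biaryl; desilylation.
- Stereochemistry: the CBS reduction sets C-6 of 12; C-6 steers the carbenoid (anti face, acetyl exo). In the ring enlargement C-2 is carried over, C-1 is made by inversion, and C-6 is erased.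

Key step: step 13

Assumption: in the CBS reduction of 6 the 2-methylalkenyl flank of the ketone is taken as the larger group, so that the (S)-catalyst gives the (1S)-indenol; if the sense is the opposite, the (R)-catalyst is used.

Abbreviations: TBS = tert-butyldimethylsilyl, TES = triethylsilyl.

## Route

Step 1
Reactants: 1 4-hydroxy-2,3-dihydro-1H-inden-1-one
Product: 2 5-bromo-4-hydroxy-2,3-dihydro-1H-inden-1-one
Conditions: NBS, i-Pr2NH (cat.), CH2Cl2, 0 °C
Reagents that add atoms: N-bromosuccinimide, O=C1CCC(=O)N1Br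
Why: Amine-mediated electrophilic bromination of a phenol, in which the N-bromoamine is delivered by hydrogen bonding to the OH group, should place bromine ortho to the hydroxyl at C-5 and not at the para position C-7.

Step 2
Reactants: 2 5-bromo-4-hydroxy-2,3-dihydro-1H-inden-1-one
Product: 3 5-bromo-4-[(tert-butyldimethylsilyl)oxy]-2,3-dihydro-1H-inden-1-one
Conditions: TBSCl, imidazole, DMF, rt to 40 °C
Reagents that add atoms: tert-butyldimethylsilyl chloride, CC(C)(C)[Si](C)(C)Cl
Why: Standard silylation of a phenol; the aryl silyl ether blocks O-alkylation and Mannich-type side reactions and comes off with fluoride at the end.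

Step 3
Reactants: 3 5-bromo-4-(TBS-oxy)indan-1-one
Product: 4 rac-5-bromo-4-[(tert-butyldimethylsilyl)oxy]-2-methyl-2,3-dihydro-1H-inden-1-one
Conditions: LiHMDS, THF, −78 °C; MeI, −78 → −20 °C
Reagents that add atoms: iodomethane, CI
Why: C-Alkylation of the kinetic lithium enolate of an aryl ketone; the new centre is racemic and is removed in step 4.

Step 4
Reactants: 4 rac-5-bromo-4-(TBS-oxy)-2-methylindan-1-one
Product: 6 5-bromo-4-[(tert-butyldimethylsilyl)oxy]-2-methyl-1H-inden-1-one, via 3-bromo ketone 5 (not isolated)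
Conditions: NBS, AIBN (cat.), PhCF3, 80 °C; then Et3N, 0 °C → rt
Reagents that add atoms: none
Why: Wohl–Ziegler bromination of the benzylic C-3 position followed by E1cB loss of HBr through the ketone enolate is the classical indanone-to-indenone sequence, and the 2-methyl group keeps the indenone from dimerising quickly.

Step 5
Reactants: 6 5-bromo-4-(TBS-oxy)-2-methyl-1H-inden-1-one
Product: 7 (1S)-5-bromo-4-[(tert-butyldimethylsilyl)oxy]-2-methyl-1H-inden-1-ol
Conditions: (S)-Me-CBS (15 mol %), catecholborane, toluene, −78 °C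
Reagents that add atoms: none
Why: Corey–Bakshi–Shibata 1,2-reduction of an α-substituted cyclic enone; the oxazaborolidine delivers hydride to one carbonyl face and sets C-1 as S.

Step 6
Reactants: 7 (1S)-5-bromo-4-(TBS-oxy)-2-methyl-1H-inden-1-ol
Product: 8 (1S)-5-bromo-4-[(tert-butyldimethylsilyl)oxy]-2-methyl-1-[(triethylsilyl)oxy]-1H-indene
Conditions: TESCl, imidazole, DMF, 0 °C
Reagents that add atoms: chlorotriethylsilane, CC[Si](CC)(CC)Cl
Why: Silylation masks the O–H bond against carbenoid insertion and adds bulk on one alkene face; short exposure to the weak base at 0 °C should not start the 1,3-proton shift of the indenol.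

Step 7
Reactants: 9 acetyl chloride
Product: 10 1-diazopropan-2-one (diazoacetone)
Conditions: TMSCHN2, MeCN/THF, 0 °C → rt; used as a solution
Reagents that add atoms: (trimethylsilyl)diazomethane, C[Si](C)(C)C=[N+]=[N-]
Why: Acylation of the diazo carbon by the acid chloride with loss of the silyl group as TMSCl (Arndt–Eistert-type diazoketone synthesis).

Step 8
Reactants: 8 (1S)-indenyl TES ether; 10 diazoacetone
Product: 12 1-[(1S,1aS,6S,6aS)-3-bromo-2-[(tert-butyldimethylsilyl)oxy]-6-hydroxy-6a-methyl-1,1a,6,6a-tetrahydrocyclopropa[a]inden-1-yl]ethan-1-one, via TES-protected cyclopropane 11 (not isolated)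
Conditions: Rh2(OAc)4 (1 mol %), CH2Cl2, rt, slow addition of 10; then PPTS, MeOH, rt
Reagents that add atoms: none
Why: Rhodium(II)-carbenoid cyclopropanation of the electron-rich trisubstituted styrene bond should occur on the face anti to the C-1 OTES group with the acetyl group exo, which fixes C-1, C-1a and C-6a relative to C-6; mild acidic methanolysis then removes only the alkyl TES ether.

Step 9
Reactants: 12 bicyclic cyclopropyl carbinol
Product: 14 1-[(1S,2R)-7-bromo-8-[(tert-butyldimethylsilyl)oxy]-1-hydroxy-3-methyl-1,2-dihydronaphthalen-2-yl]ethan-1-one, via trichloroacetimidate 13 (not isolated)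
Conditions: Cl3CCN, DBU (cat.), CH2Cl2, 0 °C; then PPTS (cat.), THF/H2O (4:1), 0 °C
Reagents that add atoms: water, O
Why: Cyclopropylcarbinyl–homoallyl ring enlargement by the mechanism described under step 13, run here on the monomer to supply the naphthol half.

Step 10
Reactants: 14 (1S,2R)-7-bromo-dihydronaphthalen-1-ol
Product: 16 1-[7-bromo-8-[(tert-butyldimethylsilyl)oxy]-1-hydroxy-3-methylnaphthalen-2-yl]ethan-1-one, via naphthalenone keto tautomer 15 (not isolated)
Conditions: Dess–Martin periodinane, NaHCO3, CH2Cl2, 0 °C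
Reagents that add atoms: none
Why: Dess–Martin oxidation of the benzylic alcohol gives a β-diketone that is the keto tautomer of a 1-naphthol and should enolise at once to the aromatic, hydrogen-bonded 2-acetyl-1-naphthol.

Step 11
Reactants: 12 bicyclic cyclopropyl carbinol
Product: 17 1-[(1S,1aS,6S,6aS)-2-[(tert-butyldimethylsilyl)oxy]-6-hydroxy-6a-methyl-3-(4,4,5,5-tetramethyl-1,3,2-dioxaborolan-2-yl)-1,1a,6,6a-tetrahydrocyclopropa[a]inden-1-yl]ethan-1-one
Conditions: B2pin2, Pd(dppf)Cl2 (5 mol %), KOAc, 1,4-dioxane, 85 °C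
Reagents that add atoms: bis(pinacolato)diboron, CC1(C)OB(OC1(C)C)B1OC(C)(C)C(C)(C)O1
Why: Miyaura borylation of the aryl bromide; the free secondary alcohol, the cyclopropyl ketone and the aryl silyl ether should be inert to acetate base.

Step 12
Reactants: 17 cyclopropane-fused aryl boronate; 16 bromonaphthol
Product: 18 1-[(1S,1aS,6S,6aS)-3-[7-acetyl-1-[(tert-butyldimethylsilyl)oxy]-8-hydroxy-6-methylnaphthalen-2-yl]-2-[(tert-butyldimethylsilyl)oxy]-6-hydroxy-6a-methyl-1,1a,6,6a-tetrahydrocyclopropa[a]inden-1-yl]ethan-1-one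
Conditions: SPhos Pd G3 (3 mol %), aq. K3PO4, THF, 40 °C
Reagents that add atoms: none
Why: Suzuki–Miyaura coupling with a biarylphosphine catalyst made for ortho-substituted partners; the biaryl has only two ortho substituents and no stereoaxis, and the base-stable cyclopropane is carried through in place of the base-labile β-hydroxy ketone.

Step 13
Reactants: 18 biaryl cyclopropyl carbinol
Product: 20 1-[(1S,2R)-7-[7-acetyl-1-[(tert-butyldimethylsilyl)oxy]-8-hydroxy-6-methylnaphthalen-2-yl]-8-[(tert-butyldimethylsilyl)oxy]-1-hydroxy-3-methyl-1,2-dihydronaphthalen-2-yl]ethan-1-one, via biaryl trichloroacetimidate 19 (not isolated)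
Conditions: Cl3CCN, DBU, CH2Cl2, 0 °C; then PPTS, THF/H2O (4:1), 0 °C
Reagents that add atoms: water, O
Why: The N-protonated imidate leaves as neutral trichloroacetamide, so C-6 should ionise at pH 4–5 to a benzylic cyclopropylcarbinyl cation; the external cyclopropane bond C-6a–C-1 cannot open because that would place the charge next to the acetyl group, and the charge is therefore passed through the ring-fusion bond C-1a–C-6a to C-1a, which is benzylic to the aryl carbon ortho to the silyloxy group. The closest known reaction type is the solvolytic cyclopropylcarbinyl-to-homoallyl ring enlargement of bicyclo[3.1.0]hexan-2-yl derivatives (thujanol to terpinen-4-ol, the i-steroid rearrangement, the Julia homoallyl synthesis). No ring is closed by bond formation: the six-membered ring arises because the zero-atom bridge of the benzo-fused bicyclo[3.1.0]hexane is cut, so that the former five-membered ring gains the acetyl-bearing carbon as a ring member and the C-3=C-4 double bond appears where the C-6–O bond leaves. C-2 of the product is the cyclopropane carbon C-1 and keeps its configuration (exo acetyl from step 8), while C-1 is formed by attack of water on C-1a from the side opposite the breaking C-1a–C-6a bond (inversion), which is also the face anti to the acetyl group, and this should give the trans (1S,2R) arrangement. The step needs capture by water to win over loss of the acidic H-2 from the cation (aromatisation to the naphthalene) and needs the product not to ionise again; the first is served by a large excess of water at 0 °C, the second by the fact that after hydrolysis the nucleofuge is gone and the benzylic alcohol should be inert at this pH.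

Step 14
Reactants: 20 bis-TBS ether of the target
Product: 21 1-[(1S,2R)-7-(7-acetyl-1,8-dihydroxy-6-methylnaphthalen-2-yl)-1,8-dihydroxy-3-methyl-1,2-dihydronaphthalen-2-yl]ethan-1-one
Conditions: TBAF, AcOH (1:1), THF, 0 °C
Reagents that add atoms: none
Why: Fluoride cleaves aryl silyl ethers quickly at 0 °C, and the acetic acid buffer keeps the medium near neutral so that neither enolate formation nor acid ionisation of the benzylic alcohol should set in.

## Compound list

1 | 4-hydroxy-2,3-dihydro-1H-inden-1-one | O=C1CCc2c1cccc2O | starting material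
2 | 5-bromo-4-hydroxy-2,3-dihydro-1H-inden-1-one | O=C1CCc2c1ccc(Br)c2O | intermediate
3 | 5-bromo-4-[(tert-butyldimethylsilyl)oxy]-2,3-dihydro-1H-inden-1-one | O=C1CCc2c1ccc(Br)c2O[Si](C)(C)C(C)(C)C | intermediate
4 | rac-5-bromo-4-[(tert-butyldimethylsilyl)oxy]-2-methyl-2,3-dihydro-1H-inden-1-one | O=C1C(C)Cc2c1ccc(Br)c2O[Si](C)(C)C(C)(C)C | intermediate
5 | 3,5-dibromo-4-[(tert-butyldimethylsilyl)oxy]-2-methyl-2,3-dihydro-1H-inden-1-one (diastereomer mixture, not isolated) | O=C1C(C)C(Br)c2c1ccc(Br)c2O[Si](C)(C)C(C)(C)C | intermediate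
6 | 5-bromo-4-[(tert-butyldimethylsilyl)oxy]-2-methyl-1H-inden-1-one | O=C1C(C)=Cc2c1ccc(Br)c2O[Si](C)(C)C(C)(C)C | intermediate
7 | (1S)-5-bromo-4-[(tert-butyldimethylsilyl)oxy]-2-methyl-1H-inden-1-ol | O[C@H]1C(C)=Cc2c1ccc(Br)c2O[Si](C)(C)C(C)(C)C | intermediate
8 | (1S)-5-bromo-4-[(tert-butyldimethylsilyl)oxy]-2-methyl-1-[(triethylsilyl)oxy]-1H-indene | CC[Si](CC)(CC)O[C@H]1C(C)=Cc2c1ccc(Br)c2O[Si](C)(C)C(C)(C)C | intermediate
9 | acetyl chloride | CC(=O)Cl | starting material
10 | 1-diazopropan-2-one | CC(=O)C=[N+]=[N-] | intermediate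
11 | 1-[(1S,1aS,6S,6aS)-3-bromo-2-[(tert-butyldimethylsilyl)oxy]-6a-methyl-6-[(triethylsilyl)oxy]-1,1a,6,6a-tetrahydrocyclopropa[a]inden-1-yl]ethan-1-one (acetyl exo, OTES anti to the cyclopropane; not isolated) | Brc1ccc2c(c1O[Si](C)(C)C(C)(C)C)[C@H]3[C@H](C(C)=O)[C@@]3(C)[C@@H]2O[Si](CC)(CC)CC | intermediate
12 | 1-[(1S,1aS,6S,6aS)-3-bromo-2-[(tert-butyldimethylsilyl)oxy]-6-hydroxy-6a-methyl-1,1a,6,6a-tetrahydrocyclopropa[a]inden-1-yl]ethan-1-one (acetyl exo, OH anti to the cyclopropane) | Brc1ccc2c(c1O[Si](C)(C)C(C)(C)C)[C@H]3[C@H](C(C)=O)[C@@]3(C)[C@@H]2O | intermediate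
13 | C-6 O-trichloroacetimidate of 12 (not isolated) | Brc1ccc2c(c1O[Si](C)(C)C(C)(C)C)[C@H]3[C@H](C(C)=O)[C@@]3(C)[C@@H]2OC(=N)C(Cl)(Cl)Cl | intermediate
14 | 1-[(1S,2R)-7-bromo-8-[(tert-butyldimethylsilyl)oxy]-1-hydroxy-3-methyl-1,2-dihydronaphthalen-2-yl]ethan-1-one (OH and acetyl trans) | Brc1ccc2c(c1O[Si](C)(C)C(C)(C)C)[C@@H](O)[C@H](C(C)=O)C(C)=C2 | intermediate
15 | 2-acetyl-7-bromo-8-[(tert-butyldimethylsilyl)oxy]-3-methylnaphthalen-1(2H)-one (keto tautomer, configurationally labile at C-2, not isolated) | Brc1ccc2c(c1O[Si](C)(C)C(C)(C)C)C(=O)[C@H](C(C)=O)C(C)=C2 | intermediate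
16 | 1-[7-bromo-8-[(tert-butyldimethylsilyl)oxy]-1-hydroxy-3-methylnaphthalen-2-yl]ethan-1-one | CC(=O)c1c(C)cc2ccc(Br)c(O[Si](C)(C)C(C)(C)C)c2c1O | intermediate
17 | 1-[(1S,1aS,6S,6aS)-2-[(tert-butyldimethylsilyl)oxy]-6-hydroxy-6a-methyl-3-(4,4,5,5-tetramethyl-1,3,2-dioxaborolan-2-yl)-1,1a,6,6a-tetrahydrocyclopropa[a]inden-1-yl]ethan-1-one | CC1(C)OB(OC1(C)C)c1ccc2c(c1O[Si](C)(C)C(C)(C)C)[C@H]3[C@H](C(C)=O)[C@@]3(C)[C@@H]2O | intermediate
18 | 1-[(1S,1aS,6S,6aS)-3-[7-acetyl-1-[(tert-butyldimethylsilyl)oxy]-8-hydroxy-6-methylnaphthalen-2-yl]-2-[(tert-butyldimethylsilyl)oxy]-6-hydroxy-6a-methyl-1,1a,6,6a-tetrahydrocyclopropa[a]inden-1-yl]ethan-1-one | CC(=O)c1c(C)cc2ccc(-c3ccc4c(c3O[Si](C)(C)C(C)(C)C)[C@H]5[C@H](C(C)=O)[C@@]5(C)[C@@H]4O)c(O[Si](C)(C)C(C)(C)C)c2c1O | intermediate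
19 | C-6 O-trichloroacetimidate of 18 (not isolated) | CC(=O)c1c(C)cc2ccc(-c3ccc4c(c3O[Si](C)(C)C(C)(C)C)[C@H]5[C@H](C(C)=O)[C@@]5(C)[C@@H]4OC(=N)C(Cl)(Cl)Cl)c(O[Si](C)(C)C(C)(C)C)c2c1O | intermediate
20 | 1-[(1S,2R)-7-[7-acetyl-1-[(tert-butyldimethylsilyl)oxy]-8-hydroxy-6-methylnaphthalen-2-yl]-8-[(tert-butyldimethylsilyl)oxy]-1-hydroxy-3-methyl-1,2-dihydronaphthalen-2-yl]ethan-1-one | CC(=O)c1c(C)cc2ccc(-c3ccc4c(c3O[Si](C)(C)C(C)(C)C)[C@@H](O)[C@H](C(C)=O)C(C)=C4)c(O[Si](C)(C)C(C)(C)C)c2c1O | intermediate
21 | 1-[(1S,2R)-7-(7-acetyl-1,8-dihydroxy-6-methylnaphthalen-2-yl)-1,8-dihydroxy-3-methyl-1,2-dihydronaphthalen-2-yl]ethan-1-one | CC(=O)c1c(C)cc2ccc(-c3ccc4c(c3O)[C@@H](O)[C@H](C(C)=O)C(C)=C4)c(O)c2c1O | target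

## Step count and risks

Total step count: 14. Longest linear sequence: 12 steps (1, 2, 3, 4, 5, 6, 8, 9, 10, 12, 13, 14).

The three steps most likely to fail:

1. Step 13 (key step). In the unsymmetrical biaryl the acidic, chelating 1-hydroxy-2-acetylnaphthalene half may take up base and imidoylating agent and buffer the acid, so that the C-6 carbinol is activated incompletely. The cation would then form slowly, and loss of H-2 (aromatisation) or loss of the trans selectivity could take over. The fallback removes the naphthol from the ionisation step and sets out from 12 and 17. Suzuki coupling of these two under the conditions of step 12 gives the C2-symmetric biaryl bis(cyclopropyl carbinol) F1. Two-fold imidate formation gives the bis(trichloroacetimidate) F2, which is not isolated and is hydrolysed under buffer as in step 9 to the bis(dihydronaphthalenol) F3. Oxidation of one of the two equivalent benzylic alcohols with a deficiency of Dess–Martin periodinane, with recycling of unreacted F3, gives the mono-diketone F4, which tautomerises to the naphthol and so rejoins the route at 20.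

2. Step 8. The carbenoid may add with poor facial selectivity with respect to the OTES group, which would lower the enantiomeric purity of everything that follows. It may also give poor exo/endo selectivity for the acetyl group, which would lead to the cis product after ring enlargement. Carbene dimerisation and ylide formation at the silyl ether oxygen are further losses. The fallback reverses the polarity of the cyclopropanation and lets a catalyst, not the substrate, set the configuration; it sets out from indenone 6. Ammonium-ylide cyclopropanation (2-bromo-N-methoxy-N-methylacetamide, Cs2CO3, catalytic cinchona-derived tertiary amine, MeCN) should give the exo Weinreb amide keto-cyclopropane F5. NaBH4 reduces the C-6 ketone to the alcohol F6; the configuration at C-6 does not matter because this centre is erased later, and the epimer with OH syn to the cyclopropane is assumed. MeMgBr converts the Weinreb amide into the methyl ketone F7, the C-6 epimer of 12. F7 replaces 12 in step 9 (via its imidate F8) and rejoins the route at 14. It also replaces 12 in steps 11 to 13 (boronate F9, biaryl F10, imidate F11) and rejoins the route at 20.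

3. Step 14. Once the phenols are free, the arene-hydrate-like benzylic alcohol may lose water during deprotection, through the enolate (E1cB) or through the ortho-quinone methide, and aromatise. The fallback changes the order of events so that the labile ring is made last and never meets fluoride; it sets out from 18. Desilylation of the robust cyclopropane 18 (TBAF, THF) gives the free-phenol biaryl cyclopropyl carbinol F12. Imidate formation at the aliphatic hydroxyl gives F13, which is not isolated, and buffered hydrolysis as in step 13 leads directly to 21.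

## Further compounds

F1 | step 13 | C2-symmetric 3,3′-linked dimer of the cyclopropyl carbinol (both halves configured as in 12, Br replaced by the biaryl bond) | c1(-c4ccc5c(c4O[Si](C)(C)C(C)(C)C)[C@H]6[C@H](C(C)=O)[C@@]6(C)[C@@H]5O)ccc2c(c1O[Si](C)(C)C(C)(C)C)[C@H]3[C@H](C(C)=O)[C@@]3(C)[C@@H]2O
F2 | step 13 | bis(O-trichloroacetimidate) of F1 | c1(-c4ccc5c(c4O[Si](C)(C)C(C)(C)C)[C@H]6[C@H](C(C)=O)[C@@]6(C)[C@@H]5OC(=N)C(Cl)(Cl)Cl)ccc2c(c1O[Si](C)(C)C(C)(C)C)[C@H]3[C@H](C(C)=O)[C@@]3(C)[C@@H]2OC(=N)C(Cl)(Cl)Cl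
F3 | step 13 | C2-symmetric 7,7′-linked bis[(1S,2R)-2-acetyl-8-(TBS-oxy)-1-hydroxy-3-methyl-1,2-dihydronaphthalene] | c1(-c3ccc4c(c3O[Si](C)(C)C(C)(C)C)[C@@H](O)[C@H](C(C)=O)C(C)=C4)ccc2c(c1O[Si](C)(C)C(C)(C)C)[C@@H](O)[C@H](C(C)=O)C(C)=C2
F4 | step 13 | mono-oxidised F3 (one half as the naphthalen-1(2H)-one keto tautomer) | c1(-c3ccc4c(c3O[Si](C)(C)C(C)(C)C)[C@@H](O)[C@H](C(C)=O)C(C)=C4)ccc2c(c1O[Si](C)(C)C(C)(C)C)C(=O)[C@H](C(C)=O)C(C)=C2
F5 | step 8 | 3-bromo-2-(TBS-oxy)-N-methoxy-N,6a-dimethyl-6-oxo-1,1a,6,6a-tetrahydrocyclopropa[a]indene-1-carboxamide (amide exo, cyclopropane carbons configured as in 12) | Brc1ccc2c(c1O[Si](C)(C)C(C)(C)C)[C@H]3[C@H](C(=O)N(C)OC)[C@@]3(C)C2=O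
F6 | step 8 | C-6 alcohol from F5 (OH syn to the cyclopropane) | Brc1ccc2c(c1O[Si](C)(C)C(C)(C)C)[C@H]3[C@H](C(=O)N(C)OC)[C@@]3(C)[C@H]2O
F7 | step 8 | C-6 epimer of 12 (OH syn to the cyclopropane) | Brc1ccc2c(c1O[Si](C)(C)C(C)(C)C)[C@H]3[C@H](C(C)=O)[C@@]3(C)[C@H]2O
F8 | step 8 | O-trichloroacetimidate of F7 | Brc1ccc2c(c1O[Si](C)(C)C(C)(C)C)[C@H]3[C@H](C(C)=O)[C@@]3(C)[C@H]2OC(=N)C(Cl)(Cl)Cl
F9 | step 8 | C-6 epimer of boronate 17 | CC1(C)OB(OC1(C)C)c1ccc2c(c1O[Si](C)(C)C(C)(C)C)[C@H]3[C@H](C(C)=O)[C@@]3(C)[C@H]2O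
F10 | step 8 | C-6 epimer of biaryl 18 | CC(=O)c1c(C)cc2ccc(-c3ccc4c(c3O[Si](C)(C)C(C)(C)C)[C@H]5[C@H](C(C)=O)[C@@]5(C)[C@H]4O)c(O[Si](C)(C)C(C)(C)C)c2c1O
F11 | step 8 | O-trichloroacetimidate of F10 | CC(=O)c1c(C)cc2ccc(-c3ccc4c(c3O[Si](C)(C)C(C)(C)C)[C@H]5[C@H](C(C)=O)[C@@]5(C)[C@H]4OC(=N)C(Cl)(Cl)Cl)c(O[Si](C)(C)C(C)(C)C)c2c1O
F12 | step 14 | desilylated 18 (free phenols, cyclopropyl carbinol intact) | CC(=O)c1c(C)cc2ccc(-c3ccc4c(c3O)[C@H]5[C@H](C(C)=O)[C@@]5(C)[C@@H]4O)c(O)c2c1O
F13 | step 14 | C-6 O-trichloroacetimidate of F12 | CC(=O)c1c(C)cc2ccc(-c3ccc4c(c3O)[C@H]5[C@H](C(C)=O)[C@@]5(C)[C@@H]4OC(=N)C(Cl)(Cl)Cl)c(O)c2c1O
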